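The spiro tetrahydrofuran (ring C: O, C9, C11, C12, C13) is disconnected at its O–C13 bond. The key step exploits the enol ether C14=C15 of ring D, which makes C14 a latent carbinol. Ring D is therefore carried as a 3-alkyl-2,5-dihydrofuran; its C13=C14 alkene is epoxidised under catalyst control, and the tertiary 9α-hydroxyl opens this temporary epoxide at C13 (5-exo, inversion). One operation thus closes ring C, forms the hindered ditertiary ether and fixes C13. The precursor is an 8β-acetoxy-9α-hydroxy-7-ketone, made from podocarpic acid by Birch reduction, ozonolysis and decarbonylation, bearing a 2-(2,5-dihydrofuran-3-yl)ethyl chain on C9.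

Key step: step 15

Remark: labdane numbering is used for all atoms once ring C of the podocarpane is cleaved (podocarpane C14 becomes labdane C17). Ring A = C1–C5, C10; ring B = C5–C10; ring C = O, C9, C11, C12, C13; ring D = C13, C14, C15, O, C16. (+)-Podocarpic acid is taken as a commercial chiral-pool material that supplies C4, C5 and C10; TBDPS = tert-butyldiphenylsilyl.

Step 1
Reactants: 1 (+)-podocarpic acid
Product: 2 methyl 12-methoxypodocarpa-8,11,13-trien-19-oate
Conditions: MeI, K2CO3, DMF, 25 °C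
Reagents that add atoms: iodomethane, CI
Why: Williamson O-methylation of the phenoxide and SN2 esterification through the carboxylate oxygen, which avoids attack at the hindered axial carbonyl; no stereocentre is involved.

Step 2
Reactants: 2 methyl 12-methoxypodocarpa-8,11,13-trien-19-oate
Product: 3 12-methoxypodocarpa-8,11,13-trien-19-ol
Conditions: LiAlH4, THF, reflux
Reagents that add atoms: none
Why: Hydride reduction of the neopentyl ester to the primary alcohol; the quaternary C4 cannot epimerise.

Step 3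
Reactants: 3 12-methoxypodocarpa-8,11,13-trien-19-ol
Product: 4 12-methoxypodocarpa-8,12-dien-19-ol
Conditions: Li, NH3(l), THF, t-BuOH, −78 to −33 °C; MeOH, then NH4Cl
Reagents that add atoms: none
Why: Birch reduction of the anisole ring should give the 2,5-dihydroanisole in which the alkyl-bearing C8 and C9 stay sp2 and C12 keeps its methoxy group as an enol ether.

Step 4
Reactants: 4 12-methoxypodocarpa-8,12-dien-19-ol
Product: 5 19-(tert-butyldiphenylsilyloxy)-12-methoxypodocarpa-8,12-diene
Conditions: TBDPSCl, imidazole, DMAP (cat.), DMF, 40 °C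
Reagents that add atoms: tert-butyl(chloro)diphenylsilane, CC(C)(C)[Si](Cl)(c1ccccc1)c1ccccc1
Why: Silylation of the primary alcohol under basic conditions that preserve the enol ether; the aryl silyl group is introduced only after the dissolving-metal step.

Step 5
Reactants: 5 19-(tert-butyldiphenylsilyloxy)-12-methoxypodocarpa-8,12-diene
Product: 6 methyl 19-(tert-butyldiphenylsilyloxy)-13-oxo-12,13-secopodocarp-8-en-12-oate (C9 bears CH2CO2Me, C8 bears CH2CHO)
Conditions: O3 (1 equiv), pyridine, CH2Cl2/MeOH, −78 °C; Me2S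
Reagents that add atoms: ozone, [O-][O+]=O
Why: Chemoselective ozonolysis: the electron-rich enol ether C12=C13 should react far faster than the hindered tetrasubstituted C8=C9 alkene, giving the C12 methyl ester and the C13 aldehyde.

Step 6
Reactants: 6 methyl 19-(tert-butyldiphenylsilyloxy)-13-oxo-12,13-secopodocarp-8-en-12-oate
Product: 7 methyl 19-(tert-butyldiphenylsilyloxy)-13,14,15,16-tetranorlabd-8-en-12-oate
Conditions: [Rh(dppp)2]Cl (5 mol%), diglyme, 160 °C
Reagents that add atoms: none
Why: Tsuji–Wilkinson decarbonylation by univalent rhodium (acyl C–H oxidative addition, CO extrusion, reductive elimination) excises C13 and leaves the C8 methyl group (C17).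

Step 7
Reactants: 7 methyl 19-(tert-butyldiphenylsilyloxy)-13,14,15,16-tetranorlabd-8-en-12-oate
Product: 8 methyl 19-(tert-butyldiphenylsilyloxy)-7-oxo-13,14,15,16-tetranorlabd-8-en-12-oate
Conditions: CrO3, 3,5-dimethylpyrazole, CH2Cl2, −20 °C
Reagents that add atoms: chromium trioxide, O=[Cr](=O)=O
Why: Chromium-mediated allylic oxidation at the ring methylene C7; C11 is deactivated by the adjacent ester and C17 is a primary position.

Step 8
Reactants: 8 methyl 19-(tert-butyldiphenylsilyloxy)-7-oxo-13,14,15,16-tetranorlabd-8-en-12-oate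
Product: 9 19-(tert-butyldiphenylsilyloxy)-13,14,15,16-tetranorlabd-8-ene-7β,12-diol
Conditions: i-Bu2AlH (5 equiv), CH2Cl2, −78 to 0 °C
Reagents that add atoms: none
Why: 1,2-Reduction of the enone and reduction of the ester to the primary alcohol; axial hydride delivery to the α face of the half-chair enone should give the pseudo-equatorial 7β-alcohol.

Step 9
Reactants: 9 19-(tert-butyldiphenylsilyloxy)-13,14,15,16-tetranorlabd-8-ene-7β,12-diol
Product: 10 19-(tert-butyldiphenylsilyloxy)-7β-hydroxy-13,14,15,16-tetranorlabd-8-en-12-yl 4-methylbenzenesulfonate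
Conditions: TsCl (1.2 equiv), pyridine, CH2Cl2, 0 °C
Reagents that add atoms: 4-methylbenzenesulfonyl chloride, Cc1ccc(cc1)S(Cl)(=O)=O
Why: Sulfonylation selective for the unhindered primary hydroxyl over the hindered secondary allylic one.

Step 10
Reactants: 11 dihydrofuran-3(2H)-one
Product: 12 2,5-dihydrofuran-3-yl trifluoromethanesulfonate
Conditions: LiN(i-Pr)2, THF, −78 °C; PhNTf2, −78 to 0 °C
Reagents that add atoms: N-phenylbis(trifluoromethanesulfonimide), FC(F)(F)S(=O)(=O)N(c1ccccc1)S(=O)(=O)C(F)(F)F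
Why: Kinetic enolisation away from the oxygen-bearing α-carbon followed by O-triflation should give the enol triflate with the ring D double bond in the 3,4-position.

Step 11
Reactants: 10 the 12-tosylate; 12 2,5-dihydrofuran-3-yl trifluoromethanesulfonate
Product: 13 19-(tert-butyldiphenylsilyloxy)-15,16-epoxylabda-8,13-dien-7β-ol
Conditions: NiBr2(dme) (10 mol%), 4,4′-di-tert-butyl-2,2′-bipyridine (10 mol%), NaI (1.5 equiv), Zn, DMA, 50 °C
Reagents that add atoms: none
Why: Nickel-catalysed reductive cross-electrophile coupling: Finkelstein exchange gives the primary iodide, its alkyl radical is captured by the alkenylnickel species formed from zerovalent nickel and the triflate, and reductive elimination forms C12–C13; the free secondary alcohol is tolerated.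

Step 12
Reactants: 13 19-(tert-butyldiphenylsilyloxy)-15,16-epoxylabda-8,13-dien-7β-ol
Product: 14 19-(tert-butyldiphenylsilyloxy)-15,16-epoxylabda-8,13-dien-7β-yl acetate
Conditions: Ac2O, pyridine, DMAP (cat.), CH2Cl2, 25 °C
Reagents that add atoms: acetic anhydride, CC(=O)OC(C)=O
Why: Acylation of the secondary allylic alcohol installs the acetyl group that is later transferred to O8.

Step 13
Reactants: 14 the 7β-acetate
Product: 17 8β-acetoxy-19-(tert-butyldiphenylsilyloxy)-15,16-epoxylabd-13-ene-7β,9α-diol, via 8α,9α-epoxide 15 (not isolated), via acetoxonium ion 16 (not isolated)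
Conditions: mCPBA (1.05 equiv), NaHCO3, CH2Cl2, −20 to 0 °C; aqueous wash; then TsOH·H2O (10 mol%), wet CH2Cl2, −20 °C
Reagents that add atoms: meta-chloroperbenzoic acid, OOC(=O)c1cccc(Cl)c1; water, O
Why: Peracid epoxidation should occur at the tetrasubstituted C8=C9 alkene (far more nucleophilic than the ring D alkene with two allylic oxygens) from the α face, anti to the C10 methyl and the 7β-acetate; acid then triggers neighbouring-group participation in which the acetate carbonyl opens the epoxide at C8 from the β face (trans-diaxial, inversion) while O9 stays α, and the cis-fused acetoxonium ion collapses through its orthoacid to the axial 8β-acetate and the equatorial 7β-alcohol.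

Step 14
Reactants: 17 the 7β,9α-diol 8β-acetate
Product: 18 8β-acetoxy-19-(tert-butyldiphenylsilyloxy)-9α-hydroxy-15,16-epoxylabd-13-en-7-one
Conditions: Dess–Martin periodinane, NaHCO3, CH2Cl2, 25 °C
Reagents that add atoms: none
Why: Dess–Martin oxidation of the only secondary alcohol gives the C7 ketone and removes the possibility of acyl migration from O8 to O7.

Step 15
Reactants: 18 8β-acetoxy-19-(tert-butyldiphenylsilyloxy)-9α-hydroxy-15,16-epoxylabd-13-en-7-one
Product: 20 (13R,14R)-8β-acetoxy-19-(tert-butyldiphenylsilyloxy)-9α,13:15,16-diepoxy-14-hydroxylabdan-7-one, via (13S,14R)-13,14-epoxide 19 (not isolated)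
Conditions: D-fructose-derived Shi ketone (0.5 equiv), KHSO5 (as Oxone), K2CO3, Bu4NHSO4, MeCN/dimethoxymethane/aq. Na2B4O7 buffer, 0 °C; extraction; then 10-camphorsulfonic acid (10 mol%), CH2Cl2, 0 °C
Reagents that add atoms: potassium peroxymonosulfate, [K+].[O-]S(=O)(=O)OO
Why: The dioxirane formed from KHSO5 and the chiral ketone transfers oxygen to the only alkene, C13=C14 of ring D, through a spiro transition state, and on acidification the protonated epoxide is opened at C13 by the tertiary 9α-hydroxyl with backside displacement. The closest known reaction type is the Shi epoxidation followed by acid-catalysed epoxy-alcohol cyclisation, as used for polyether tetrahydrofurans. Ring C (O, C9, C11, C12, C13) closes in the 5-exo-tet mode as a spiro ring on ring D, and no other ring is formed. C13 is set by two linked elements, the catalyst-controlled face of epoxidation (the (13S,14R)-epoxide is expected by analogy with 1-substituted cycloalkenes) and the stereospecific inversion in the opening, while C14 (hydroxyl trans to O9) comes from the same epoxidation and is erased in step 16. The step needs attack at the tertiary C13 and not at C14 (6-endo), which the better cation-stabilising centre and the five-membered transition state secure, and it needs the 9-hydroxyl to be the only nucleophile in reach, which holds because O8 is acetylated, O19 is silylated and the acetate carbonyl would have to close an eight-membered ring. Because C14–C15 is still saturated during the acid treatment, loss of a C16 proton cannot aromatise ring D to a furan.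

Step 16
Reactants: 20 the spiro ether 14-alcohol
Product: 21 (13S)-8β-acetoxy-19-(tert-butyldiphenylsilyloxy)-9α,13:15,16-diepoxylabd-14-en-7-one
Conditions: Burgess reagent (methyl N-(triethylammoniosulfonyl)carbamate), toluene, 60 °C; work-up over Et3N-treated silica
Reagents that add atoms: none
Why: Burgess dehydration (syn elimination of the sulfamate ester) of the secondary C14 alcohol; C13 is quaternary, so only a C15 hydrogen can be lost, giving the C14=C15 enol ether without acid.

Step 17
Reactants: 21 the 19-silyl ether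
Product: 22 (13S)-8β-acetoxy-9α,13:15,16-diepoxy-19-hydroxylabd-14-en-7-one (CNP0239339.2)
Conditions: Bu4NF, AcOH (1:1), THF, 25–40 °C
Reagents that add atoms: none
Why: Fluoride-mediated cleavage of the silyl ether, buffered with acetic acid, should leave the acid-labile enol ether, the tertiary acetate and the ketone untouched.

Compound list
1 | (+)-podocarpic acid (12-hydroxypodocarpa-8,11,13-trien-19-oic acid) | Oc1ccc2CC[C@H]3[C@@](C)(C(=O)O)CCC[C@]3(C)c2c1 | starting material
2 | methyl 12-methoxypodocarpa-8,11,13-trien-19-oate | COc1ccc2CC[C@H]3[C@@](C)(C(=O)OC)CCC[C@]3(C)c2c1 | intermediate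
3 | 12-methoxypodocarpa-8,11,13-trien-19-ol | COc1ccc2CC[C@H]3[C@@](C)(CO)CCC[C@]3(C)c2c1 | intermediate
4 | 12-methoxypodocarpa-8,12-dien-19-ol | COC1=CCC=2CC[C@H]3[C@@](C)(CO)CCC[C@]3(C)C=2C1 | intermediate
5 | 19-(tert-butyldiphenylsilyloxy)-12-methoxypodocarpa-8,12-diene | COC1=CCC=2CC[C@H]3[C@@](C)(CO[Si](c4ccccc4)(c4ccccc4)C(C)(C)C)CCC[C@]3(C)C=2C1 | intermediate
6 | methyl 19-(tert-butyldiphenylsilyloxy)-13-oxo-12,13-secopodocarp-8-en-12-oate | COC(=O)CC=1[C@@]2(C)CCC[C@](C)(CO[Si](c3ccccc3)(c3ccccc3)C(C)(C)C)[C@@H]2CCC=1CC=O | intermediate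
7 | methyl 19-(tert-butyldiphenylsilyloxy)-13,14,15,16-tetranorlabd-8-en-12-oate | COC(=O)CC=1[C@@]2(C)CCC[C@](C)(CO[Si](c3ccccc3)(c3ccccc3)C(C)(C)C)[C@@H]2CCC=1C | intermediate
8 | methyl 19-(tert-butyldiphenylsilyloxy)-7-oxo-13,14,15,16-tetranorlabd-8-en-12-oate | COC(=O)CC=1[C@@]2(C)CCC[C@](C)(CO[Si](c3ccccc3)(c3ccccc3)C(C)(C)C)[C@@H]2CC(=O)C=1C | intermediate
9 | 19-(tert-butyldiphenylsilyloxy)-13,14,15,16-tetranorlabd-8-ene-7β,12-diol | OCCC=1[C@@]2(C)CCC[C@](C)(CO[Si](c3ccccc3)(c3ccccc3)C(C)(C)C)[C@@H]2C[C@H](O)C=1C | intermediate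
10 | 19-(tert-butyldiphenylsilyloxy)-7β-hydroxy-13,14,15,16-tetranorlabd-8-en-12-yl 4-methylbenzenesulfonate | Cc1ccc(cc1)S(=O)(=O)OCCC=1[C@@]2(C)CCC[C@](C)(CO[Si](c3ccccc3)(c3ccccc3)C(C)(C)C)[C@@H]2C[C@H](O)C=1C | intermediate
11 | dihydrofuran-3(2H)-one | O=C1CCOC1 | starting material
12 | 2,5-dihydrofuran-3-yl trifluoromethanesulfonate | FC(F)(F)S(=O)(=O)OC1=CCOC1 | intermediate
13 | 19-(tert-butyldiphenylsilyloxy)-15,16-epoxylabda-8,13-dien-7β-ol | C1OCC=C1CCC=2[C@@]3(C)CCC[C@](C)(CO[Si](c4ccccc4)(c4ccccc4)C(C)(C)C)[C@@H]3C[C@H](O)C=2C | intermediate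
14 | 19-(tert-butyldiphenylsilyloxy)-15,16-epoxylabda-8,13-dien-7β-yl acetate | C1OCC=C1CCC=2[C@@]3(C)CCC[C@](C)(CO[Si](c4ccccc4)(c4ccccc4)C(C)(C)C)[C@@H]3C[C@H](OC(C)=O)C=2C | intermediate
15 | 19-(tert-butyldiphenylsilyloxy)-8α,9α:15,16-diepoxylabd-13-en-7β-yl acetate | C1OCC=C1CC[C@@]23O[C@]2(C)[C@@H](OC(C)=O)C[C@H]2[C@@](C)(CO[Si](c4ccccc4)(c4ccccc4)C(C)(C)C)CCC[C@]32C | intermediate (not isolated)
16 | 7β,8β-acetoxonium ion (2-methyl-1,3-dioxolan-2-ylium bridging O7 and O8) of the 9α-ol | CC1=[O+][C@@]2(C)[C@@H](O1)C[C@H]3[C@@](C)(CO[Si](c4ccccc4)(c4ccccc4)C(C)(C)C)CCC[C@]3(C)[C@@]2(O)CCC1=CCOC1 | intermediate (not isolated)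
17 | 8β-acetoxy-19-(tert-butyldiphenylsilyloxy)-15,16-epoxylabd-13-ene-7β,9α-diol | CC(=O)O[C@@]1(C)[C@@H](O)C[C@H]2[C@@](C)(CO[Si](c3ccccc3)(c3ccccc3)C(C)(C)C)CCC[C@]2(C)[C@@]1(O)CCC1=CCOC1 | intermediate
18 | 8β-acetoxy-19-(tert-butyldiphenylsilyloxy)-9α-hydroxy-15,16-epoxylabd-13-en-7-one | CC(=O)O[C@@]1(C)C(=O)C[C@H]2[C@@](C)(CO[Si](c3ccccc3)(c3ccccc3)C(C)(C)C)CCC[C@]2(C)[C@@]1(O)CCC1=CCOC1 | intermediate
19 | (13S,14R)-8β-acetoxy-19-(tert-butyldiphenylsilyloxy)-9α-hydroxy-13,14:15,16-diepoxylabdan-7-one | CC(=O)O[C@@]1(C)C(=O)C[C@H]2[C@@](C)(CO[Si](c3ccccc3)(c3ccccc3)C(C)(C)C)CCC[C@]2(C)[C@@]1(O)CC[C@]12COC[C@H]1O2 | intermediate (not isolated)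
20 | (13R,14R)-8β-acetoxy-19-(tert-butyldiphenylsilyloxy)-9α,13:15,16-diepoxy-14-hydroxylabdan-7-one | CC(=O)O[C@@]1(C)C(=O)C[C@H]2[C@@](C)(CO[Si](c3ccccc3)(c3ccccc3)C(C)(C)C)CCC[C@]2(C)[C@@]12CC[C@@]1([C@H](O)COC1)O2 | intermediate
21 | (13S)-8β-acetoxy-19-(tert-butyldiphenylsilyloxy)-9α,13:15,16-diepoxylabd-14-en-7-one | CC(=O)O[C@@]1(C)C(=O)C[C@H]2[C@@](C)(CO[Si](c3ccccc3)(c3ccccc3)C(C)(C)C)CCC[C@]2(C)[C@@]12CC[C@@]1(C=COC1)O2 | intermediate
22 | (13S)-8β-acetoxy-9α,13:15,16-diepoxy-19-hydroxylabd-14-en-7-one | CC(=O)O[C@@]1(C)C(=O)C[C@H]2[C@@](C)(CO)CCC[C@]2(C)[C@@]12CC[C@@]1(C=COC1)O2 | target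

Total step count: 17. Longest linear sequence: 16 (steps 1–9 and 11–17).

Steps most likely to fail

Step 13. The acid stage may ionise the C9–O bond of the tetrasubstituted epoxide and shift the C10 methyl (or contract the ring) before the acetate participates at C8. The orthoacid may also collapse the wrong way, or the acetyl may migrate from O8 to O7. The fallback sets out from 13 and returns at 18; it avoids any carbocation. Alcohol 13 would be oxidised with MnO2 to 19-(tert-butyldiphenylsilyloxy)-15,16-epoxylabda-8,13-dien-7-one F1. Weitz–Scheffer epoxidation (H2O2, NaOH, MeOH) should attack C9 axially from the α face, leave the ring D alkene alone and give the 8α,9α-epoxy ketone F2. SmI2 (THF, −78 °C) would cleave the C8–O bond to the samarium enolate, which is trapped with Ac2O as the 7-acetoxy-7-en-9α-ol F3. mCPBA, directed by the 9α-hydroxyl and kept off the β face by the C10 methyl, should give the 7β-acetoxy-7α,8α-epoxide F4. Heating in toluene at 100 °C should shift the acetoxy group from C7 to C8 with inversion (thermal enol ester epoxide rearrangement) and deliver 18.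

Step 15. Oxygen transfer to the ring D alkene, which is deactivated by two allylic C–O bonds, may be slow and poorly face-selective, and the pH 10.5 medium may open ring B by retro-aldol cleavage. The fallback sets out from 18 and returns at 21. Iodoetherification (N-iodosuccinimide, NaHCO3, MeCN, 0 °C) would close ring C by 5-exo attack of O9 on C13 of the iodonium ion and give (13R,14R)-8β-acetoxy-19-(tert-butyldiphenylsilyloxy)-9α,13:15,16-diepoxy-14-iodolabdan-7-one F5. Facial selectivity is then substrate-controlled, so F5 would have to be separated from its C13/C14 epimer by chromatography. E2 loss of HI towards C15 (DBU, toluene, 80 °C) would give 21.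

Step 6. The allyl rhodium hydride formed after CO extrusion may reductively eliminate at C9 and move the double bond to the exocyclic C8=C17 position, or the β,γ-unsaturated aldehyde may isomerise into conjugation at 160 °C. The fallback sets out from 6 and returns at 7. Pinnick oxidation (NaClO2, NaH2PO4, 2-methyl-2-butene, t-BuOH/H2O) would give the acid, 12-methyl hydrogen 19-(tert-butyldiphenylsilyloxy)-12,13-secopodocarp-8-ene-12,13-dioate F6. Coupling with N-hydroxypyridine-2-thione (DCC, DMAP) would give the Barton ester F7. Photolysis with t-BuSH (Barton decarboxylation) should deliver hydrogen to the unhindered primary terminus of the allyl radical and give 7.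

Further compounds
F1 | step 13 | 19-(tert-butyldiphenylsilyloxy)-15,16-epoxylabda-8,13-dien-7-one | C1OCC=C1CCC=2[C@@]3(C)CCC[C@](C)(CO[Si](c4ccccc4)(c4ccccc4)C(C)(C)C)[C@@H]3CC(=O)C=2C
F2 | step 13 | 19-(tert-butyldiphenylsilyloxy)-8α,9α:15,16-diepoxylabd-13-en-7-one | C1OCC=C1CC[C@@]23O[C@]2(C)C(=O)C[C@H]2[C@@](C)(CO[Si](c4ccccc4)(c4ccccc4)C(C)(C)C)CCC[C@]32C
F3 | step 13 | 7-acetoxy-19-(tert-butyldiphenylsilyloxy)-15,16-epoxylabda-7,13-dien-9α-ol | CC(=O)OC=1C[C@H]2[C@@](C)(CO[Si](c3ccccc3)(c3ccccc3)C(C)(C)C)CCC[C@]2(C)[C@@](O)(CCC2=CCOC2)C=1C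
F4 | step 13 | 7β-acetoxy-19-(tert-butyldiphenylsilyloxy)-7α,8α:15,16-diepoxylabd-13-en-9α-ol | CC(=O)O[C@@]12C[C@H]3[C@@](C)(CO[Si](c4ccccc4)(c4ccccc4)C(C)(C)C)CCC[C@]3(C)[C@@](O)(CCC3=CCOC3)[C@]1(C)O2
F5 | step 15 | (13R,14R)-8β-acetoxy-19-(tert-butyldiphenylsilyloxy)-9α,13:15,16-diepoxy-14-iodolabdan-7-one | CC(=O)O[C@@]1(C)C(=O)C[C@H]2[C@@](C)(CO[Si](c3ccccc3)(c3ccccc3)C(C)(C)C)CCC[C@]2(C)[C@@]12CC[C@@]1([C@H](I)COC1)O2
F6 | step 6 | 12-methyl hydrogen 19-(tert-butyldiphenylsilyloxy)-12,13-secopodocarp-8-ene-12,13-dioate | COC(=O)CC=1[C@@]2(C)CCC[C@](C)(CO[Si](c3ccccc3)(c3ccccc3)C(C)(C)C)[C@@H]2CCC=1CC(O)=O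
F7 | step 6 | 2-thioxopyridin-1(2H)-yl ester of acid F6 | COC(=O)CC=1[C@@]2(C)CCC[C@](C)(CO[Si](c3ccccc3)(c3ccccc3)C(C)(C)C)[C@@H]2CCC=1CC(=O)ON1C=CC=CC1=S
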